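## Retrosynthetic overview

- 1 + 2 → 3: the aryl–prenyl bond is made first, by decarboxylative radical prenylation of benzoquinone (key step). Quinone 3 is then the acceptor for tetronic acid 4, which forms the aryl–C3 bond and delivers the hydroquinone ring of 5 with no protecting groups.
- 6 + 7 → (8) → 9 → 10 → 11 → (12) → 13: pyran ring by chromene annulation, the C3 carbinol by catalytic asymmetric epoxidation and benzylic reductive opening, CHO from the bromide.
- 5 + 13 → (14) → 15: the exocyclic C5=CH bond is made last, by vinylogous aldol condensation under thermodynamic (Z) control.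
- Ring order: the quinone ring becomes the hydroquinone ring (steps 1–2), the butenolide ring is bought as tetronic acid, the pyran ring is closed in step 3; no ring is formed after that.

Assumption: the SMILES is read as the 5Z alkylidene with an R carbinol at C3 of the chroman ring; tetronic acid units are drawn as the 4-hydroxy enol tautomer.

## Route

Step 1
Reactants: 1 1,4-benzoquinone; 2 4-methylpent-3-enoic acid
Product: 3 2-(3-methylbut-2-en-1-yl)-1,4-benzoquinone
Conditions: 1 (2.5 equiv), AgNO3 (0.2 equiv), (NH4)2S2O8 (1.3 equiv), MeCN–H2O 1:1, 65 °C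
Reagents that add atoms: none
Why: Divalent silver generated from AgNO3 and peroxydisulfate decarboxylates 2 to the 1,1-dimethylallyl radical, which adds through its unhindered CH2 terminus to the electron-poor quinone, and the adduct radical is reoxidised to the quinone (Jacobsen–Torssell, Minisci-type radical alkylation); excess 1 suppresses double prenylation.

Step 2
Reactants: 3 2-(3-methylbut-2-en-1-yl)-1,4-benzoquinone; 4 tetronic acid (4-hydroxyfuran-2(5H)-one)
Product: 5 3-[2,5-dihydroxy-4-(3-methylbut-2-en-1-yl)phenyl]-4-hydroxyfuran-2(5H)-one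
Conditions: 4 (1.5 equiv), NaOAc (0.1 equiv), degassed MeCN–H2O 1:1, slow addition of 3, 20 °C, Ar
Reagents that add atoms: none
Why: Michael addition of the acidic 1,3-dicarbonyl carbon C3 to the quinone occurs mainly at C5 (β to the carbonyl that is not deactivated by the prenyl donor, hence para to prenyl), and enolisation gives the hydroquinone directly; keeping 3 limiting avoids redox exchange and oxidative cyclisation of 5.

Step 3
Reactants: 6 4-bromophenol; 7 3-methylbut-2-enal
Product: 9 6-bromo-2,2-dimethyl-2H-chromene, via ortho-quinone methide 8 (not isolated)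
Conditions: PhB(OH)2 (1.0 equiv), AcOH, toluene, reflux, Dean–Stark
Reagents that add atoms: none
Why: Phenylboronic acid templates an ortho-specific condensation of the phenol and the enal to dienone 8, which closes by oxa-6π electrocyclisation (formal [3+3] chromene annulation).

Step 4
Reactants: 9 6-bromo-2,2-dimethyl-2H-chromene
Product: 10 (3R,4R)-6-bromo-3,4-epoxy-2,2-dimethylchromane
Conditions: (R,R)-(salen)MnCl [(R,R)-N,N'-bis(3,5-di-tert-butylsalicylidene)cyclohexane-1,2-diamine manganese chloride] (4 mol %), 4-phenylpyridine N-oxide (0.2 equiv), aq. NaOCl (pH 11.3), CH2Cl2, 0 °C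
Reagents that add atoms: sodium hypochlorite, [Na+].[O-]Cl
Why: Jacobsen–Katsuki epoxidation of a cis-disubstituted aryl-conjugated alkene, for which 2,2-dimethylchromenes typically give ≥95% ee; the (R,R)-catalyst delivers oxygen to the face that gives the (3R,4R)-epoxide, so the C3 configuration of the target is set here.

Step 5
Reactants: 10 (3R,4R)-6-bromo-3,4-epoxy-2,2-dimethylchromane
Product: 11 (3R)-6-bromo-2,2-dimethylchroman-3-ol
Conditions: LiAlH4 (1.0 equiv), THF, 0 °C; H2O, aq. NaOH work-up
Reagents that add atoms: none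
Why: Regioselective reductive epoxide opening, in which hydride attacks the benzylic C4 (SN2; C3 is shielded by the adjacent quaternary carbon), so the C3–O bond and its R configuration are untouched; the aryl bromide is inert at 0 °C.

Step 6
Reactants: 11 (3R)-6-bromo-2,2-dimethylchroman-3-ol
Product: 13 (3R)-3-hydroxy-2,2-dimethylchromane-6-carbaldehyde, via dilithio species 12 (not isolated)
Conditions: n-BuLi (2.3 equiv), THF, −78 °C; DMF (3 equiv), −78 → 0 °C; H2O
Reagents that add atoms: N,N-dimethylformamide, CN(C)C=O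
Why: O–H deprotonation followed by bromine–lithium exchange gives 12, whose aryl carbanion is formylated by DMF (Bouveault formylation) without touching the carbinol centre.

Step 7
Reactants: 5 3-[2,5-dihydroxy-4-(3-methylbut-2-en-1-yl)phenyl]-4-hydroxyfuran-2(5H)-one; 13 (3R)-3-hydroxy-2,2-dimethylchromane-6-carbaldehyde
Product: 15 (5Z)-3-[2,5-dihydroxy-4-(3-methylbut-2-en-1-yl)phenyl]-4-hydroxy-5-{[(3R)-3-hydroxy-2,2-dimethylchroman-6-yl]methylidene}furan-2(5H)-one, via aldol adduct 14 (not isolated)
Conditions: 13 (1.1 equiv), DBU (3 equiv), degassed MeCN, 60 °C, Ar; acidic aqueous work-up (pH 3)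
Reagents that add atoms: none
Why: Vinylogous aldol condensation, in which the C5 carbanion of the 3-aryltetronate adds to the non-enolisable aldehyde and carbinol 14 loses water by E1cB under equilibrating conditions to give the thermodynamically preferred Z-alkylidene (aryl anti to the C4 oxygen); the remote R carbinol is unaffected.

## Compound list

1 | 1,4-benzoquinone | O=C1C=CC(=O)C=C1 | starting material
2 | 4-methylpent-3-enoic acid | CC(C)=CCC(=O)O | starting material
3 | 2-(3-methylbut-2-en-1-yl)-1,4-benzoquinone | CC(C)=CCC1=CC(=O)C=CC1=O | intermediate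
4 | tetronic acid (4-hydroxyfuran-2(5H)-one) | O=C1C=C(O)CO1 | starting material
5 | 3-[2,5-dihydroxy-4-(3-methylbut-2-en-1-yl)phenyl]-4-hydroxyfuran-2(5H)-one | CC(C)=CCc1cc(O)c(C2=C(O)COC2=O)cc1O | intermediate
6 | 4-bromophenol | Oc1ccc(Br)cc1 | starting material
7 | 3-methylbut-2-enal | CC(C)=CC=O | starting material
8 | (6Z)-4-bromo-6-(3-methylbut-2-en-1-ylidene)cyclohexa-2,4-dien-1-one (ortho-quinone methide, not isolated) | CC(C)=C/C=C1\C(=O)C=CC(Br)=C1 | intermediate
9 | 6-bromo-2,2-dimethyl-2H-chromene | CC1(C)C=Cc2cc(Br)ccc2O1 | intermediate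
10 | (3R,4R)-6-bromo-3,4-epoxy-2,2-dimethylchromane (cis-fused epoxide) | CC1(C)Oc2ccc(Br)cc2[C@H]2O[C@@H]12 | intermediate
11 | (3R)-6-bromo-2,2-dimethylchroman-3-ol | Brc1ccc2c(c1)C[C@@H](O)C(C)(C)O2 | intermediate
12 | lithium (3R)-6-lithio-2,2-dimethylchroman-3-olate (not isolated) | [Li]c1ccc2c(c1)C[C@@H](O[Li])C(C)(C)O2 | intermediate
13 | (3R)-3-hydroxy-2,2-dimethylchromane-6-carbaldehyde | O=Cc1ccc2c(c1)C[C@@H](O)C(C)(C)O2 | intermediate
14 | 3-[2,5-dihydroxy-4-(3-methylbut-2-en-1-yl)phenyl]-4-hydroxy-5-{hydroxy[(3R)-3-hydroxy-2,2-dimethylchroman-6-yl]methyl}furan-2(5H)-one (diastereomer mixture at C5 and the new carbinol carbon, not isolated) | CC(C)=CCc1cc(O)c(cc1O)C1=C(O)C(OC1=O)C(O)c1ccc2c(c1)C[C@@H](O)C(C)(C)O2 | intermediate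
15 | (5Z)-3-[2,5-dihydroxy-4-(3-methylbut-2-en-1-yl)phenyl]-4-hydroxy-5-{[(3R)-3-hydroxy-2,2-dimethylchroman-6-yl]methylidene}furan-2(5H)-one | CC(C)=CCc1cc(O)c(C2=C(O)/C(=C/c3ccc4c(c3)C[C@@H](O)C(C)(C)O4)OC2=O)cc1O | target

## Step count and risks

Total steps: 7. Longest linear sequence: 5 (steps 3, 4, 5, 6, 7).

**Step 1.** The allyl radical can also react through its tertiary terminus, 3 can be prenylated a second time, and yields of such quinone alkylations are moderate. The fallback makes the same bond by a polar route and sets out from 1. Addition of tributyl(3-methylbut-2-en-1-yl)stannane with BF3·OEt2 in CH2Cl2 at −78 °C gives 2-(3-methylbut-2-en-1-yl)benzene-1,4-diol F1. Oxidation of F1 with Ag2O in Et2O comes back to the route at 3.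

**Step 2.** Attack at C6 or C3 gives regioisomers. Product 5 can also exchange redox state with unreacted 3 and then cyclise oxidatively to a furobenzofuranone, or cyclodehydrate if the medium turns acidic. The fallback replaces conjugate addition by cross-coupling on an aryl bromide and sets out from 3 and 4.
- 1,4-Addition of bromide to 3 (Me3SiBr, Et4NBr cat., MeCN, 0 °C, aqueous work-up) gives 2-bromo-5-(3-methylbut-2-en-1-yl)benzene-1,4-diol F2, and minor isomers are removed by crystallisation at this simple stage.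
- MOMCl and i-Pr2NEt in CH2Cl2 give 1-bromo-2,5-bis(methoxymethoxy)-4-(3-methylbut-2-en-1-yl)benzene F3.
- Palladium-catalysed C3-arylation of 4 gives 3-[2,5-bis(methoxymethoxy)-4-(3-methylbut-2-en-1-yl)phenyl]-4-hydroxyfuran-2(5H)-one F4. Conditions are Pd(OAc)2, 2-di-tert-butylphosphino-2',4',6'-triisopropylbiphenyl, K3PO4, 1,4-dioxane, 90 °C, by analogy with arylation of cyclic 1,3-diones and tetramic acids.
- Dilute HCl in MeOH at 40 °C removes the acetals and comes back to the route at 5.

**Step 7.** The condensation runs on an unprotected hydroquinone and needs the poorly acidic C5–H of a tetronate to react with an electron-rich aldehyde. Air oxidation of the hydroquinone, low conversion or E/Z mixtures are possible. The fallback is a stepwise directed aldol on protected partners and sets out from 5 and 13.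
- MOMCl and i-Pr2NEt convert 5 into 3-[2,5-bis(methoxymethoxy)-4-(3-methylbut-2-en-1-yl)phenyl]-4-(methoxymethoxy)furan-2(5H)-one F5.
- Et3SiCl and imidazole convert 13 into (3R)-2,2-dimethyl-3-(triethylsilyloxy)chromane-6-carbaldehyde F6.
- Deprotonation of F5 at C5 with LDA (THF, −78 °C) and addition to F6 gives 3-[2,5-bis(methoxymethoxy)-4-(3-methylbut-2-en-1-yl)phenyl]-5-{hydroxy[(3R)-2,2-dimethyl-3-(triethylsilyloxy)chroman-6-yl]methyl}-4-(methoxymethoxy)furan-2(5H)-one F7.
- HCl in MeOH at 40 °C dehydrates the benzylic carbinol and removes the acetal and silyl groups in one operation, arriving at 15.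

Further compounds
F1 | step 1 | 2-(3-methylbut-2-en-1-yl)benzene-1,4-diol | CC(C)=CCc1cc(O)ccc1O
F2 | step 2 | 2-bromo-5-(3-methylbut-2-en-1-yl)benzene-1,4-diol | CC(C)=CCc1cc(O)c(Br)cc1O
F3 | step 2 | 1-bromo-2,5-bis(methoxymethoxy)-4-(3-methylbut-2-en-1-yl)benzene | CC(C)=CCc1cc(OCOC)c(Br)cc1OCOC
F4 | step 2 | 3-[2,5-bis(methoxymethoxy)-4-(3-methylbut-2-en-1-yl)phenyl]-4-hydroxyfuran-2(5H)-one | CC(C)=CCc1cc(OCOC)c(C2=C(O)COC2=O)cc1OCOC
F5 | step 7 | 3-[2,5-bis(methoxymethoxy)-4-(3-methylbut-2-en-1-yl)phenyl]-4-(methoxymethoxy)furan-2(5H)-one | CC(C)=CCc1cc(OCOC)c(C2=C(OCOC)COC2=O)cc1OCOC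
F6 | step 7 | (3R)-2,2-dimethyl-3-(triethylsilyloxy)chromane-6-carbaldehyde | O=Cc1ccc2c(c1)C[C@@H](O[Si](CC)(CC)CC)C(C)(C)O2
F7 | step 7 | 3-[2,5-bis(methoxymethoxy)-4-(3-methylbut-2-en-1-yl)phenyl]-5-{hydroxy[(3R)-2,2-dimethyl-3-(triethylsilyloxy)chroman-6-yl]methyl}-4-(methoxymethoxy)furan-2(5H)-one | CC(C)=CCc1cc(OCOC)c(cc1OCOC)C1=C(OCOC)C(OC1=O)C(O)c1ccc2c(c1)C[C@@H](O[Si](CC)(CC)CC)C(C)(C)O2
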